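**Plan**

- Retrosynthesis: the acetate is removed first. The cyclohexadienone ring (C1′ = spiro carbon = C5 of the benzo[7]annulene, C4′ = carbonyl) is then cut at two bonds on opposite sides, C1′–C6′ and C3′–C4′, which leaves a benzosuberane carrying a 2-methoxyethylidene group on C5 and methyl 2,3-dimethoxyacrylate.
- Enabling feature: the 3′,5′-dimethoxycyclohexa-2′,5′-dien-4′-one ring is the bis(enol methyl ether) of a 1,2,3-trione, and its spiro carbon C5 is both benzylic and allylic. C5–C2′–C3′ can therefore act as a 1-methoxyallyl anion and C4′–C5′–C6′ as an acyl/β-methoxyvinyl double electrophile, so one acylation plus one 6π closure with loss of methoxide gives the dienone directly.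
- Further cuts: the C5 side arm goes back to a C5 ketone, the C4a–C5 bond to an aryl bromide and a δ-lactone carbonyl, the lactone to an acrylate (ring-closing metathesis), and C8–C9 to a crotylboration of 2-bromo-3,4,5-trimethoxybenzaldehyde.
- Forward order: C8–C9 chain, temporary lactone ring, C7 methyl, seven-membered ring, side arm, dienone ring last, then desilylation and acetylation.
- Stereochemistry: C9 and C8 come from the catalyst-controlled syn-crotylboration, C7 from substrate-controlled anti addition of a cuprate to the lactone. The spiro carbon is not stereogenic.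

Key step: step 10

Remark: the (R)-configured phosphoric acid of step 1 is assumed to favour the aldehyde face that gives the 1R carbinol, as with simple benzaldehydes; the antipodal acid would be taken if the ortho-bromo group inverted this.
Remark: benzo[7]annulene positions are numbered so that the benzylic carbon on C4a is C5 and the oxygen-bearing benzylic carbon is C9; metal alkoxides and enolates that are only protonated on aqueous work-up are counted with their products.

**Route**

Step 1
Reactants: 1 2-bromo-3,4,5-trimethoxybenzaldehyde; 2 cis-crotylboronic acid pinacol ester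
Product: 3 (1R,2S)-1-(2-bromo-3,4,5-trimethoxyphenyl)-2-methylbut-3-en-1-ol
Conditions: (R)-TRIP [(R)-3,3′-bis(2,4,6-triisopropylphenyl)-1,1′-binaphthyl-2,2′-diyl hydrogen phosphate] (5 mol %), toluene, −30 °C
Reagents that add atoms: none
Why: Chiral phosphoric acid-catalysed crotylboration runs through a closed chair transition state, so the Z-boronate should give the syn pair and the catalyst should select the aldehyde face that sets C9 (1R) and with it C8 (2S).

Step 2
Reactants: 3 (1R,2S)-1-(2-bromo-3,4,5-trimethoxyphenyl)-2-methylbut-3-en-1-ol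
Product: 4 (1R,2S)-1-(2-bromo-3,4,5-trimethoxyphenyl)-2-methylbut-3-en-1-yl prop-2-enoate
Conditions: acryloyl chloride, Et3N, DMAP (cat.), CH2Cl2, 0 °C
Reagents that add atoms: acryloyl chloride, C=CC(=O)Cl
Why: Standard DMAP-catalysed O-acylation of a secondary alcohol, which touches no stereocentre.

Step 3
Reactants: 4 (1R,2S)-1-(2-bromo-3,4,5-trimethoxyphenyl)-2-methylbut-3-en-1-yl prop-2-enoate
Product: 5 (5S,6R)-6-(2-bromo-3,4,5-trimethoxyphenyl)-5-methyl-5,6-dihydro-2H-pyran-2-one
Conditions: second-generation Grubbs catalyst (H2IMes)(PCy3)Cl2Ru=CHPh (5 mol %), CH2Cl2, 40 °C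
Reagents that add atoms: none
Why: Ring-closing metathesis of the acrylate with the terminal alkene should close the six-membered unsaturated lactone with loss of ethene, the cis relation of methyl and aryl following from the syn alcohol.

Step 4
Reactants: 5 (5S,6R)-6-(2-bromo-3,4,5-trimethoxyphenyl)-5-methyl-5,6-dihydro-2H-pyran-2-one
Product: 6 (4R,5S,6R)-6-(2-bromo-3,4,5-trimethoxyphenyl)-4,5-dimethyloxan-2-one
Conditions: Me2CuLi (from MeLi, CuI), Et2O, −78 → −40 °C
Reagents that add atoms: lithium dimethylcuprate (Me2CuLi), [Li+].C[Cu-]C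
Why: Cuprate conjugate addition to a 5,6-dihydropyran-2-one should occur anti to the adjacent pseudoaxial C5 methyl group, which sets the new centre (C7 of the target, 4R here) trans to it.

Step 5
Reactants: 6 (4R,5S,6R)-6-(2-bromo-3,4,5-trimethoxyphenyl)-4,5-dimethyloxan-2-one
Product: 8 (7R,8S,9R)-9-hydroxy-2,3,4-trimethoxy-7,8-dimethyl-6,7,8,9-tetrahydro-5H-benzo[7]annulen-5-one, via hemiketal alkoxide 7 (not isolated)
Conditions: t-BuLi (2.1 equiv), THF, −100 → −78 °C
Reagents that add atoms: none
Why: Bromine–lithium exchange should outrun attack of t-BuLi on the lactone, and the aryllithium then acylates itself on the lactone carbonyl lying 1,3-diaxial to it (Parham cyclisation); the bridged alkoxide 7 resists over-addition and opens on work-up to the seven-membered hydroxy ketone with all three stereocentres untouched.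

Step 6
Reactants: 8 (7R,8S,9R)-9-hydroxy-2,3,4-trimethoxy-7,8-dimethyl-6,7,8,9-tetrahydro-5H-benzo[7]annulen-5-one
Product: 9 (7R,8S,9R)-9-[(tert-butyldimethylsilyl)oxy]-2,3,4-trimethoxy-7,8-dimethyl-6,7,8,9-tetrahydro-5H-benzo[7]annulen-5-one
Conditions: TBSCl, imidazole, DMF, 23 → 40 °C
Reagents that add atoms: tert-butyldimethylsilyl chloride, CC(C)(C)[Si](C)(C)Cl
Why: Standard silyl ether formation at the secondary benzylic hydroxyl of the open hydroxy-ketone tautomer, the tertiary hydroxyl of any transannular hemiketal tautomer being too hindered to compete.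

Step 7
Reactants: 9 (7R,8S,9R)-9-[(tert-butyldimethylsilyl)oxy]-2,3,4-trimethoxy-7,8-dimethyl-6,7,8,9-tetrahydro-5H-benzo[7]annulen-5-one
Product: 10 (7R,8S,9R)-9-[(tert-butyldimethylsilyl)oxy]-5-ethenyl-2,3,4-trimethoxy-7,8-dimethyl-6,7,8,9-tetrahydro-5H-benzo[7]annulen-5-ol (both C5 epimers)
Conditions: CH2=CHMgBr, CeCl3, THF, −78 → 0 °C
Reagents that add atoms: vinylmagnesium bromide, C=C[Mg]Br
Why: CeCl3-mediated 1,2-addition of a vinyl Grignard reagent to a hindered, enolisable aryl ketone; the configuration of the new carbinol carbon is irrelevant because it is planarised in step 8.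

Step 8
Reactants: 10 (7R,8S,9R)-9-[(tert-butyldimethylsilyl)oxy]-5-ethenyl-2,3,4-trimethoxy-7,8-dimethyl-6,7,8,9-tetrahydro-5H-benzo[7]annulen-5-ol
Product: 11 tert-butyl{[(7R,8S,9R)-2,3,4-trimethoxy-5-(2-methoxyethylidene)-7,8-dimethyl-6,7,8,9-tetrahydro-5H-benzo[7]annulen-9-yl]oxy}dimethylsilane (both alkene isomers)
Conditions: PPTS (10 mol %), MeOH, 0 → 23 °C
Reagents that add atoms: methanol, CO
Why: Acid-catalysed SN1′ allylic transposition, in which the tertiary, benzylic, allylic cation is captured reversibly by methanol and should funnel under thermodynamic control to the primary allyl methyl ether with the styrene-type alkene (either alkene geometry serves in step 10).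

Step 9
Reactants: 12 methyl 2-methoxyacetate
Product: 14 methyl (2Z)-2,3-dimethoxyprop-2-enoate, via formyl enolate 13 (not isolated)
Conditions: NaH, HCO2Me, THF, 0 → 23 °C; then Me2SO4, DMF, 23 °C
Reagents that add atoms: methyl formate, COC=O; dimethyl sulfate, COS(=O)(=O)OC
Why: Crossed Claisen formylation of the ester enolate followed by O-methylation of the formyl enolate with a hard electrophile should give the β-methoxyacrylate, the isomer with the 3-methoxy group trans to the ester being the expected major one.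

Step 10
Reactants: 11 tert-butyl{[(7R,8S,9R)-2,3,4-trimethoxy-5-(2-methoxyethylidene)-7,8-dimethyl-6,7,8,9-tetrahydro-5H-benzo[7]annulen-9-yl]oxy}dimethylsilane; 14 methyl (2Z)-2,3-dimethoxyprop-2-enoate
Product: 19 (7R,8S,9R)-9-[(tert-butyldimethylsilyl)oxy]-2,3,3′,4,5′-pentamethoxy-7,8-dimethyl-6,7,8,9-tetrahydrospiro[benzo[7]annulene-5,1′-cyclohexa[2,5]dien]-4′-one, via lithiated ether 15 (not isolated), via α-methoxy ketone 16 (not isolated), via trienolate 17 (not isolated), via cyclohexadienolate 18 (not isolated)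
Conditions: s-BuLi, TMEDA, THF, −78 °C; then addition to 14 premixed with KN(SiMe3)2, THF, −78 → 23 °C
Reagents that add atoms: none
Why: Proposed new method: s-BuLi removes a proton from the CH2OMe group of 11 (allylic, α to oxygen, conjugated through C5 to the arene) to give the 1-methoxyallyl anion 15, which is acylated by ester 14 at its unhindered α-carbon (C3′–C4′ bond) to give ketone 16, and KN(SiMe3)2 at once removes the doubly activated proton between carbonyl and methoxy group to give hexatrien-3-olate 17. Disrotatory 6π electrocyclisation of 17 joins C5 to the β-methoxyvinyl carbon (C1′–C6′ bond) and gives cyclohexadienolate 18, from which methoxide departs by E1cB to leave the cross-conjugated dienone; the closest known reaction types are the α-acylation of oxygen-stabilised allyllithiums and the oxyanion-accelerated 6π electrocyclisation of hexatrien-3-olates formed in ring expansions of 1-alkenylcyclobutenolates, here fed by a Claisen-type acylation and ended by β-elimination. The single new ring is closed in this pericyclic step with all six ring atoms inside the triene (formally a 6-endo attack of the dienolate γ-carbon on the alkoxyvinyl terminus), and loss of methoxide makes the closure irreversible. No stereocentre results, because the two arms on the spiro carbon of 19 are identical and the transient centres of 16 and 18 are erased by enolisation and elimination. The step needs α- rather than γ-acylation of the allyl anion (the γ-carbon C5 is fully substituted and shielded by the ortho-methoxyarene), the Z enolate geometry that places both vinyl arms cis (secured by chelation of the metal between the enolate oxygen and the C3′ methoxy group), and no proton transfer from 16 to unreacted 15 (secured by adding 15 to the ester premixed with the amide base, so that the carbanion is always the minor species).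

Step 11
Reactants: 19 (7R,8S,9R)-9-[(tert-butyldimethylsilyl)oxy]-2,3,3′,4,5′-pentamethoxy-7,8-dimethyl-6,7,8,9-tetrahydrospiro[benzo[7]annulene-5,1′-cyclohexa[2,5]dien]-4′-one
Product: 20 (7R,8S,9R)-9-hydroxy-2,3,3′,4,5′-pentamethoxy-7,8-dimethyl-6,7,8,9-tetrahydrospiro[benzo[7]annulene-5,1′-cyclohexa[2,5]dien]-4′-one
Conditions: HF·pyridine, pyridine, THF, 0 → 23 °C
Reagents that add atoms: none
Why: Fluoride-mediated silyl ether cleavage under buffered, weakly acidic conditions that should neither ionise the benzylic C9–O bond nor generate an alkoxide able to add to the dienone.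

Step 12
Reactants: 20 (7R,8S,9R)-9-hydroxy-2,3,3′,4,5′-pentamethoxy-7,8-dimethyl-6,7,8,9-tetrahydrospiro[benzo[7]annulene-5,1′-cyclohexa[2,5]dien]-4′-one
Product: 21 (7R,8S,9R)-2,3,3′,4,5′-pentamethoxy-7,8-dimethyl-4′-oxo-6,7,8,9-tetrahydrospiro[benzo[7]annulene-5,1′-cyclohexa[2,5]dien]-9-yl acetate
Conditions: Ac2O, pyridine, DMAP (cat.), CH2Cl2, 0 °C
Reagents that add atoms: acetic anhydride, CC(=O)OC(C)=O
Why: DMAP-catalysed acetylation of the secondary benzylic alcohol with retention at C9 should give the target.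

**Compound list**

1 | 2-bromo-3,4,5-trimethoxybenzaldehyde | O=Cc1cc(OC)c(OC)c(OC)c1Br | starting material
2 | (Z)-2-(but-2-en-1-yl)-4,4,5,5-tetramethyl-1,3,2-dioxaborolane (cis-crotylboronic acid pinacol ester) | C/C=C\CB1OC(C)(C)C(C)(C)O1 | starting material
3 | (1R,2S)-1-(2-bromo-3,4,5-trimethoxyphenyl)-2-methylbut-3-en-1-ol | C=C[C@H](C)[C@@H](O)c1cc(OC)c(OC)c(OC)c1Br | intermediate
4 | (1R,2S)-1-(2-bromo-3,4,5-trimethoxyphenyl)-2-methylbut-3-en-1-yl prop-2-enoate | C=C[C@H](C)[C@@H](OC(=O)C=C)c1cc(OC)c(OC)c(OC)c1Br | intermediate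
5 | (5S,6R)-6-(2-bromo-3,4,5-trimethoxyphenyl)-5-methyl-5,6-dihydro-2H-pyran-2-one | O=C1C=C[C@H](C)[C@@H](O1)c1cc(OC)c(OC)c(OC)c1Br | intermediate
6 | (4R,5S,6R)-6-(2-bromo-3,4,5-trimethoxyphenyl)-4,5-dimethyloxan-2-one | O=C1C[C@@H](C)[C@H](C)[C@@H](O1)c1cc(OC)c(OC)c(OC)c1Br | intermediate
7 | lithium (7R,8S,9R)-2,3,4-trimethoxy-7,8-dimethyl-6,7,8,9-tetrahydro-5H-5,9-epoxybenzo[7]annulen-5-olate (bridgehead C5 fixed by the bridge) | [Li+].[O-]C12C[C@@H](C)[C@H](C)[C@@H](O1)c1cc(OC)c(OC)c(OC)c12 | intermediate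
8 | (7R,8S,9R)-9-hydroxy-2,3,4-trimethoxy-7,8-dimethyl-6,7,8,9-tetrahydro-5H-benzo[7]annulen-5-one | O=C1C[C@@H](C)[C@H](C)[C@@H](O)c2cc(OC)c(OC)c(OC)c21 | intermediate
9 | (7R,8S,9R)-9-[(tert-butyldimethylsilyl)oxy]-2,3,4-trimethoxy-7,8-dimethyl-6,7,8,9-tetrahydro-5H-benzo[7]annulen-5-one | O=C1C[C@@H](C)[C@H](C)[C@@H](O[Si](C)(C)C(C)(C)C)c2cc(OC)c(OC)c(OC)c21 | intermediate
10 | (7R,8S,9R)-9-[(tert-butyldimethylsilyl)oxy]-5-ethenyl-2,3,4-trimethoxy-7,8-dimethyl-6,7,8,9-tetrahydro-5H-benzo[7]annulen-5-ol (both C5 epimers) | C=CC1(O)C[C@@H](C)[C@H](C)[C@@H](O[Si](C)(C)C(C)(C)C)c2cc(OC)c(OC)c(OC)c21 | intermediate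
11 | tert-butyl{[(7R,8S,9R)-2,3,4-trimethoxy-5-(2-methoxyethylidene)-7,8-dimethyl-6,7,8,9-tetrahydro-5H-benzo[7]annulen-9-yl]oxy}dimethylsilane (both alkene isomers) | COCC=C1C[C@@H](C)[C@H](C)[C@@H](O[Si](C)(C)C(C)(C)C)c2cc(OC)c(OC)c(OC)c21 | intermediate
12 | methyl 2-methoxyacetate | COCC(=O)OC | starting material
13 | sodium 2,3-dimethoxy-3-oxoprop-1-en-1-olate | [Na+].[O-]C=C(OC)C(=O)OC | intermediate
14 | methyl (2Z)-2,3-dimethoxyprop-2-enoate | CO/C=C(\OC)C(=O)OC | intermediate
15 | lithium 1-methoxy-2-[(7R,8S,9R)-9-[(tert-butyldimethylsilyl)oxy]-2,3,4-trimethoxy-7,8-dimethyl-6,7,8,9-tetrahydro-5H-benzo[7]annulen-5-ylidene]ethan-1-ide | [Li+].CO[CH-]C=C1C[C@@H](C)[C@H](C)[C@@H](O[Si](C)(C)C(C)(C)C)c2cc(OC)c(OC)c(OC)c21 | intermediate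
16 | (1Z)-5-[(7R,8S,9R)-9-[(tert-butyldimethylsilyl)oxy]-2,3,4-trimethoxy-7,8-dimethyl-6,7,8,9-tetrahydro-5H-benzo[7]annulen-5-ylidene]-1,2,4-trimethoxypent-1-en-3-one (both C4 epimers) | CO/C=C(\OC)C(=O)C(OC)C=C1C[C@@H](C)[C@H](C)[C@@H](O[Si](C)(C)C(C)(C)C)c2cc(OC)c(OC)c(OC)c21 | intermediate
17 | potassium (1Z)-5-[(7R,8S,9R)-9-[(tert-butyldimethylsilyl)oxy]-2,3,4-trimethoxy-7,8-dimethyl-6,7,8,9-tetrahydro-5H-benzo[7]annulen-5-ylidene]-1,2,4-trimethoxypenta-1,3-dien-3-olate | [K+].CO/C=C(\OC)C([O-])=C(OC)C=C1C[C@@H](C)[C@H](C)[C@@H](O[Si](C)(C)C(C)(C)C)c2cc(OC)c(OC)c(OC)c21 | intermediate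
18 | potassium (7R,8S,9R)-9-[(tert-butyldimethylsilyl)oxy]-2,3,3′,4,5′,6′-hexamethoxy-7,8-dimethyl-6,7,8,9-tetrahydrospiro[benzo[7]annulene-5,1′-cyclohexa[2,4]dien]-4′-olate (spiro carbon and C6′ unassigned) | [K+].COC1C(OC)=C([O-])C(OC)=CC12C[C@@H](C)[C@H](C)[C@@H](O[Si](C)(C)C(C)(C)C)c1cc(OC)c(OC)c(OC)c12 | intermediate
19 | (7R,8S,9R)-9-[(tert-butyldimethylsilyl)oxy]-2,3,3′,4,5′-pentamethoxy-7,8-dimethyl-6,7,8,9-tetrahydrospiro[benzo[7]annulene-5,1′-cyclohexa[2,5]dien]-4′-one | COC1=CC2(C=C(OC)C1=O)C[C@@H](C)[C@H](C)[C@@H](O[Si](C)(C)C(C)(C)C)c1cc(OC)c(OC)c(OC)c12 | intermediate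
20 | (7R,8S,9R)-9-hydroxy-2,3,3′,4,5′-pentamethoxy-7,8-dimethyl-6,7,8,9-tetrahydrospiro[benzo[7]annulene-5,1′-cyclohexa[2,5]dien]-4′-one | COC1=CC2(C=C(OC)C1=O)C[C@@H](C)[C@H](C)[C@@H](O)c1cc(OC)c(OC)c(OC)c12 | intermediate
21 | (7R,8S,9R)-2,3,3′,4,5′-pentamethoxy-7,8-dimethyl-4′-oxo-6,7,8,9-tetrahydrospiro[benzo[7]annulene-5,1′-cyclohexa[2,5]dien]-9-yl acetate (CNP0143674.1) | COC1=CC2(C=C(OC)C1=O)C[C@@H](C)[C@H](C)[C@@H](OC(C)=O)c1cc(OC)c(OC)c(OC)c12 | target

**Step count**

Total steps: 12. Longest linear sequence: 11 steps (steps 1–8 and 10–12); step 9 is a one-step side branch.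

**Steps most likely to fail**

1. Step 10 (proposed new method). The allyl anion may be acylated at the wrong terminus, may be quenched by proton transfer from the first-formed ketone, or the crowded trienolate may not ring-close before it decomposes. The fallback builds the ring at the 1,3-dione level by the classical dimedone sequence and sets out from ketone 9.
   - Addition of CH3C≡CMgBr with CeCl3 would give the propargylic alcohol F1.
   - Meyer–Schuster rearrangement (Ph3PAuNTf2 cat., wet toluene) would give the methyl enone F2.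
   - Michael addition of dimethyl malonate to the β,β-disubstituted enone, followed by Claisen ring closure (NaOMe, MeOH, reflux), would give the dioxo ester F3.
   - Saponification and mild acidification (NaOH, then AcOH, 50 °C) would decarboxylate it to the spiro-1,3-dione F4.
   - Oxidation of the carbon between the carbonyls with Dess–Martin periodinane and pyridine would give the trione F5.
   - Double O-methylation of its two enols (Me2SO4, K2CO3, acetone) comes back to the route at 19.

2. Step 5. Attack of t-BuLi on the lactone carbonyl or enolisation of the lactone may outrun bromine–lithium exchange and ring closure. The fallback changes the acyl acceptor and sets out from lactone 6: aminolysis with MeNH(OMe)·HCl and i-PrMgCl would give the hydroxy N-methoxy-N-methylamide F6. Deprotonation of its hydroxyl with n-BuLi, then exchange with t-BuLi, would let the aryllithium close onto the amide through a stable chelated tetrahedral intermediate. Work-up comes back to the route at 8.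

3. Step 8. The silyl group may be lost, the C9 oxygen may capture the cation, or elimination to a diene may compete with methanol capture at the primary terminus. The fallback avoids cations altogether and sets out from ketone 9: Peterson olefination with the enolate from ethyl (trimethylsilyl)acetate and LiN(i-Pr)2 would give the enoate F7, reduction with i-Bu2AlH the allylic alcohol F8, and methylation with NaH and MeI comes back to the route at 11 (alcohol 10 is bypassed).

**Further compounds**

F1 | step 10 | (7R,8S,9R)-9-[(tert-butyldimethylsilyl)oxy]-2,3,4-trimethoxy-7,8-dimethyl-5-(prop-1-yn-1-yl)-6,7,8,9-tetrahydro-5H-benzo[7]annulen-5-ol | CC#CC1(O)C[C@@H](C)[C@H](C)[C@@H](O[Si](C)(C)C(C)(C)C)c2cc(OC)c(OC)c(OC)c21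
F2 | step 10 | 1-[(7R,8S,9R)-9-[(tert-butyldimethylsilyl)oxy]-2,3,4-trimethoxy-7,8-dimethyl-6,7,8,9-tetrahydro-5H-benzo[7]annulen-5-ylidene]propan-2-one | CC(=O)C=C1C[C@@H](C)[C@H](C)[C@@H](O[Si](C)(C)C(C)(C)C)c2cc(OC)c(OC)c(OC)c21
F3 | step 10 | methyl (7R,8S,9R)-9-[(tert-butyldimethylsilyl)oxy]-2,3,4-trimethoxy-7,8-dimethyl-3′,5′-dioxo-6,7,8,9-tetrahydrospiro[benzo[7]annulene-5,1′-cyclohexane]-2′-carboxylate | COC(=O)C1C(=O)CC(=O)CC12C[C@@H](C)[C@H](C)[C@@H](O[Si](C)(C)C(C)(C)C)c1cc(OC)c(OC)c(OC)c12
F4 | step 10 | (7R,8S,9R)-9-[(tert-butyldimethylsilyl)oxy]-2,3,4-trimethoxy-7,8-dimethyl-6,7,8,9-tetrahydrospiro[benzo[7]annulene-5,1′-cyclohexane]-3′,5′-dione | O=C1CC(=O)CC2(C1)C[C@@H](C)[C@H](C)[C@@H](O[Si](C)(C)C(C)(C)C)c1cc(OC)c(OC)c(OC)c12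
F5 | step 10 | (7R,8S,9R)-9-[(tert-butyldimethylsilyl)oxy]-2,3,4-trimethoxy-7,8-dimethyl-6,7,8,9-tetrahydrospiro[benzo[7]annulene-5,1′-cyclohexane]-3′,4′,5′-trione | O=C1CC2(CC(=O)C1=O)C[C@@H](C)[C@H](C)[C@@H](O[Si](C)(C)C(C)(C)C)c1cc(OC)c(OC)c(OC)c12
F6 | step 5 | (3R,4S,5R)-5-(2-bromo-3,4,5-trimethoxyphenyl)-5-hydroxy-N-methoxy-N,3,4-trimethylpentanamide | CON(C)C(=O)C[C@@H](C)[C@H](C)[C@@H](O)c1cc(OC)c(OC)c(OC)c1Br
F7 | step 8 | ethyl 2-[(7R,8S,9R)-9-[(tert-butyldimethylsilyl)oxy]-2,3,4-trimethoxy-7,8-dimethyl-6,7,8,9-tetrahydro-5H-benzo[7]annulen-5-ylidene]acetate | CCOC(=O)C=C1C[C@@H](C)[C@H](C)[C@@H](O[Si](C)(C)C(C)(C)C)c2cc(OC)c(OC)c(OC)c21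
F8 | step 8 | 2-[(7R,8S,9R)-9-[(tert-butyldimethylsilyl)oxy]-2,3,4-trimethoxy-7,8-dimethyl-6,7,8,9-tetrahydro-5H-benzo[7]annulen-5-ylidene]ethan-1-ol | OCC=C1C[C@@H](C)[C@H](C)[C@@H](O[Si](C)(C)C(C)(C)C)c2cc(OC)c(OC)c(OC)c21
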